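**Retrosynthetic overview**
1. Three rings are joined through two adjacent spiro carbons. Ring A is a 5-methoxy-4,4,6-trimethylcyclohex-5-ene-1,3-dione (in ring order: spiro carbon, enone C=O, C–Me, C–OMe, CMe2, lone ketone C=O). Ring B is a cyclopentane (B1 = the spiro carbon of ring A, B2 = CH–iPr, B3 and B4 = CH2, B5). Ring C is a 6,6-dimethylbicyclo[3.1.1]heptane whose C2 is B5.
2. Feature used: B1 and B5 are vicinal quaternary carbons and B1 carries both ring-A carbonyls. Written as geminal esters, these carbonyls make B5 the acceptor carbon of an alkylidene malonate and then make B1 an electrophilic radical, so the two ring-B bonds flanking the quaternary pair (B4–B5 and B1–B2) can be formed in one radical annulation.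
3. Key disconnection: ring B and a γ-lactone (B1–C(=O)–O–CMe2–B2) from the nopinone alkylidene malonate and the 4-methylpent-3-enyl radical of an N-acyloxyphthalimide. The lactone distinguishes the two carbonyls on B1.
4. Ring A is built last: methyl enol ether ⇐ trione ⇐ Dieckmann closure (CMe2 carbon onto the lone-ketone carbon) ⇐ C-acylation (enone carbonyl to C–Me carbon) of the kinetic enolate of 2-methylpentan-3-one by the acid chloride of the former lactone carbonyl, after the lactone C–O bond has been reduced to the isopropyl C–H.
5. Ring order: C (bought as (+)-β-pinene), then B together with the lactone, then A.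

Key step: step 4

Remark on the chemistry: (+)-β-pinene is assumed to be enantiopure, so its bridgeheads alone fix the absolute configuration; the labels B1–B5 and pinane C1–C7 defined above are used throughout.

**Step 1**
Reactants: 1 (1R,5R)-(+)-β-pinene
Product: 3 (1S,5R)-(−)-nopinone, via secondary ozonide 2 (not isolated)
Conditions: O3, CH2Cl2, −78 °C; then Me2S, −78 °C → rt
Reagents that add atoms: ozone, [O-][O+]=O
Why: Ozonolysis (Criegee mechanism) of the exocyclic 1,1-disubstituted alkene with reductive work-up should give the ketone, and neither bridgehead stereocentre is touched.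

**Step 2**
Reactants: 3 (1S,5R)-(−)-nopinone; 4 dimethyl malonate
Product: 5 dimethyl 2-[(1S,5R)-6,6-dimethylbicyclo[3.1.1]heptan-2-ylidene]malonate
Conditions: TiCl4 (2 equiv), pyridine (4 equiv), THF, 0 °C → rt
Reagents that add atoms: none
Why: The TiCl4–pyridine variant of the Knoevenagel condensation is the one that works for ketones (titanium malonate enolate adds to the TiCl4-activated carbonyl, then the titanium-bound oxygen is lost); the two esters are identical, so there is no alkene geometry to control, and the buffered medium should leave the cyclobutane and the α-bridgehead centre intact.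

**Step 3**
Reactants: 6 5-methylhex-4-enoic acid; 7 N-hydroxyphthalimide
Product: 8 N-(5-methylhex-4-enoyloxy)phthalimide
Conditions: iPrN=C=NiPr, DMAP (cat.), CH2Cl2, 0 °C → rt
Reagents that add atoms: none
Why: Steglich-type carbodiimide esterification (DMAP-catalysed acyl transfer from the O-acylisourea to the N–OH group) should give the redox-active ester; the trisubstituted alkene is inert and no stereocentre is involved.

**Step 4**
Reactants: 5 dimethyl 2-[(1S,5R)-6,6-dimethylbicyclo[3.1.1]heptan-2-ylidene]malonate; 8 N-(5-methylhex-4-enoyloxy)phthalimide
Product: 9 cis-fused lactone ester of the spiro cyclopentane (lactone C=O and CO2Me on B1, lactone O–CMe2 on B2, B5 = pinane C2)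
Conditions: fac-Ir(ppy)3 (1 mol %), 8 (2 equiv, in portions), degassed CH2Cl2 (0.5 M in 5), blue LEDs (450 nm), rt
Reagents that add atoms: none
Why: Proposed new method: photoexcited fac-Ir(ppy)3 (trivalent iridium) transfers an electron to ester 8, which fragments to phthalimide anion, CO2 and the 4-methylpent-3-enyl radical; this nucleophilic radical adds to the electron-poor ring carbon of 5 (bond B4–B5), the electrophilic malonyl radical so formed attacks the CH end of its own electron-rich trisubstituted alkene (bond B1–B2), and tetravalent iridium oxidises the resulting tertiary radical to a cation that the carbonyl oxygen of the cis ester captures, the O-methyl lactonium ion finally passing its methyl group to phthalimide anion. The closest known reactions are photoredox decarboxylative Giese additions of N-acyloxyphthalimides to alkylidene malonates and the Mn(OAc)3 (trivalent manganese) 5-exo cyclisation–lactonisation of alkenyl malonates; merging them is reasonable because the cycle is redox-neutral, so nothing in the flask reduces the malonyl radical before it cyclises, and radical polarity is matched in both C–C bond formations. Ring B closes by radical 5-exo-trig attack, and the γ-lactone closes by a five-membered cationic O-cyclisation (ester carbonyl oxygen onto the tertiary carbocation, then O-demethylation). B5 is set by approach of the radical to the alkene face anti to the gem-dimethyl bridge of the pinane; B2 is set in the chair-like 5-exo transition state, where the bulky bridgehead C1 on B5 sits pseudo-equatorial so that the alkene arm ends up trans to C1 and cis to the C3 methylene; B1 follows from B2 because only the ester cis to the cationic arm can lactonise, which also marks that carbonyl as the future enone carbonyl of ring A. The step needs addition to 5 to outrun loss of the primary radical (helped by a high concentration of 5 and an excess of 8, while the reversible 3-exo closure of this homoallyl radical is degenerate and costs nothing), 5-exo over 6-endo closure (the gem-dimethyl alkene terminus blocks 6-endo attack and leads to a tertiary radical) and lactonisation over proton loss from the cation (the cis carbonyl is held within reach).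

**Step 5**
Reactants: 9 cis-fused lactone ester
Product: 10 malonic half-ester acid (B1 carries CO2H cis to the B2 isopropyl group and CO2Me trans to it)
Conditions: Et3SiH (10 equiv), CF3CO2H–CH2Cl2 (1:1), CF3SO3H (0.2 equiv), 0 °C → rt
Reagents that add atoms: none
Why: Ionic hydrogenation: the acid ionises the tertiary alkyl–oxygen bond of the lactone (the same alkyl–oxygen cleavage by which tert-butyl esters are removed) and the large excess of silane traps the exocyclic tertiary cation by hydride transfer, so the new C–H is made outside the ring and B1, B2 and B5 are not touched, while the methyl ester and the saturated pinane should tolerate the medium.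

**Step 6**
Reactants: 10 malonic half-ester acid
Product: 11 acid chloride (COCl in place of CO2H on B1)
Conditions: (COCl)2 (2 equiv), DMF (cat.), CH2Cl2, 0 °C → rt; evaporate
Reagents that add atoms: oxalyl chloride, ClC(=O)C(=O)Cl
Why: Vilsmeier-catalysed conversion of a carboxylic acid into its acid chloride; the α-carbon is quaternary, so neither ketene formation nor epimerisation is possible, and the methyl ester is inert.

**Step 7**
Reactants: 11 acid chloride; 12 2-methylpentan-3-one
Product: 14 β-diketone ester, via lithium enolate 13 (not isolated)
Conditions: 12 (2.4 equiv), LiN(iPr)2 (2.3 equiv), THF, −78 °C; then 11, −78 → 0 °C; aq. NH4Cl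
Reagents that add atoms: none
Why: Crossed Claisen-type C-acylation of a preformed kinetic lithium enolate: LiN(iPr)2 at −78 °C deprotonates the ethyl CH2 and not the isopropyl CH, the acid chloride is far more reactive than the neighbouring methyl ester, and the second equivalent of enolate takes up the acidic proton of the product (any enol ester from O-acylation is itself an acyl donor towards the excess enolate and should be drawn on to the same lithium diketonate); the new CH(Me) centre is epimerisable and is erased in step 8.

**Step 8**
Reactants: 14 β-diketone ester
Product: 15 spiro trione with ring A closed (drawn as its 5-hydroxy enol)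
Conditions: LiN(iPr)2 (3.2 equiv), THF, −78 °C → rt; then 1 M HCl
Reagents that add atoms: none
Why: Dieckmann (intramolecular Claisen) condensation through the β-diketone dianion: the second deprotonation can occur only at the isopropyl CH, whose carbanion should close the six-membered ring onto the methyl ester (6-exo-trig), driven by loss of methoxide and formation of the stabilised cyclic β-diketonate; B1 is quaternary and cannot epimerise, so the former lactone carbonyl is fixed as the enone carbonyl next to the C–Me carbon and the former ester carbonyl as the lone ketone next to CMe2.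

**Step 9**
Reactants: 15 spiro trione
Product: 16 CNP0307059.1 (target)
Conditions: Me3SiCHN2 (2 M in hexanes), MeOH–toluene (1:4), 0 °C → rt
Reagents that add atoms: trimethylsilyldiazomethane, C[Si](C)(C)C=[N+]=[N-]
Why: O-methylation of the acidic cyclic enol by a diazoalkane, which alkylates oxygen and not carbon; the enol oxygen on the carbon between the ring CMe2 and the C–Me carbon is less shielded than the oxygen on the carbon next to B1, which lies under the cis isopropyl group and the pinane, so the 5-methoxy-1,3-dione pattern of the target should predominate, and any regioisomeric ether could be separated and hydrolysed back to 15.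

**Compound list**
1 | (1R,5R)-(+)-β-pinene | C=C1CC[C@@H]2C[C@H]1C2(C)C | starting material
2 | secondary ozonide of 1 (spiro 1,2,4-trioxolane on pinane C2, both spiro epimers) | C1OOC2(O1)CC[C@@H]3C[C@H]2C3(C)C | intermediate (not isolated)
3 | (1S,5R)-(−)-nopinone, (1S,5R)-6,6-dimethylbicyclo[3.1.1]heptan-2-one | O=C1CC[C@@H]2C[C@H]1C2(C)C | intermediate
4 | dimethyl malonate | COC(=O)CC(=O)OC | starting material
5 | dimethyl 2-[(1S,5R)-6,6-dimethylbicyclo[3.1.1]heptan-2-ylidene]malonate | COC(=O)C(C(=O)OC)=C1CC[C@@H]2C[C@H]1C2(C)C | intermediate
6 | 5-methylhex-4-enoic acid | CC(C)=CCCC(=O)O | starting material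
7 | N-hydroxyphthalimide | O=C1c2ccccc2C(=O)N1O | starting material
8 | N-(5-methylhex-4-enoyloxy)phthalimide (1,3-dioxoisoindolin-2-yl 5-methylhex-4-enoate) | CC(C)=CCCC(=O)ON1C(=O)c2ccccc2C1=O | intermediate
9 | lactone ester: methyl 3,3-dimethyl-1-oxo-hexahydrocyclopenta[c]furan-6a-carboxylate spiro-linked at C6 (B5) to pinane C2; cis ring fusion, B4 anti and B1 syn to the gem-dimethyl bridge, lactone on the ring-B face that carries pinane C3 | O=C1OC(C)(C)[C@H]2CC[C@@]3(CC[C@@H]4C[C@H]3C4(C)C)[C@@]12C(=O)OC | intermediate
10 | half-ester acid: spiro[cyclopentane–pinane] with CO2H (cis to iPr) and CO2Me on B1 and isopropyl on B2 | OC(=O)[C@@]2(C(=O)OC)[C@@H](C(C)C)CC[C@@]21CC[C@@H]2C[C@H]1C2(C)C | intermediate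
11 | acid chloride of 10 | ClC(=O)[C@@]2(C(=O)OC)[C@@H](C(C)C)CC[C@@]21CC[C@@H]2C[C@H]1C2(C)C | intermediate
12 | 2-methylpentan-3-one | CCC(=O)C(C)C | starting material
13 | lithium enolate of 12 (4-methylpent-2-en-3-olate, enolate geometry immaterial) | CC=C(O[Li])C(C)C | intermediate (not isolated)
14 | β-diketone ester: B1 carries CO2Me and the 2,4-dimethyl-3-oxopentanoyl group (cis to iPr; epimers and enol forms at the CH(Me) carbon) | CC(C)C(=O)C(C)C(=O)[C@@]2(C(=O)OC)[C@@H](C(C)C)CC[C@@]21CC[C@@H]2C[C@H]1C2(C)C | intermediate
15 | spiro trione, 5-hydroxy-4,4,6-trimethylcyclohex-5-ene-1,3-dione ring A on B1 (enol tautomer) | OC1=C(C)C(=O)[C@@]2(C(=O)C1(C)C)[C@@H](C(C)C)CC[C@@]21CC[C@@H]2C[C@H]1C2(C)C | intermediate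
16 | CNP0307059.1 | COC1=C(C)C(=O)[C@@]2(C(=O)C1(C)C)[C@@H](C(C)C)CC[C@@]21CC[C@@H]2C[C@H]1C2(C)C | target

**Step count**
Total: 9 steps. Longest linear sequence: 8 steps from 1 (steps 1, 2, 4, 5, 6, 7, 8, 9); step 3 is a one-step side branch.

**Steps most likely to fail**

1. Step 4 (key step).
   - What may go wrong: the primary radical may be reduced or may dimerise before it adds to the hindered tetrasubstituted acceptor; catalyst turnover may stall if oxidation of the tertiary radical by tetravalent iridium is slow; and the 5-exo closure may show poor facial selectivity at B2.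
   - Fallback (known chemistry, sets out from 5, returns at 9): 4-methylpent-3-enylmagnesium bromide F1, made from commercial 5-bromo-2-methylpent-2-ene and Mg in THF, would be added to 5 with CuBr·SMe2 (10 mol %) and Me3SiCl in THF at −40 °C. Copper-catalysed conjugate addition, again anti to the gem-dimethyl bridge, should give the saturated malonate F2. Heating F2 with Mn(OAc)3·2H2O (2.2 equiv, trivalent manganese) in AcOH at 70 °C should generate the same malonyl radical, which closes 5-exo; a second equivalent of trivalent manganese oxidises the tertiary radical to the cation, which lactonises to 9.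

2. Step 5.
   - What may go wrong: internal return of the cation to the lactone may be so fast that little is reduced, or proton loss and re-protonation of the cation may outrun hydride capture and scramble B2.
   - Fallback (no cation at the exocyclic carbon, sets out from 9, rejoins at 16): excess lithium enolate 13 (LiN(iPr)2, THF, −78 → 0 °C) would open the lactone at its carbonyl to the tertiary alkoxide of hydroxy diketone ester F3. More LiN(iPr)2 in the same flask would close ring A through the dianion to hydroxy trione F4. Me3SiCHN2 in MeOH–toluene, with acid kept away so that the tertiary alcohol does not add to the neighbouring enone carbonyl, would give hydroxy methyl enol ether F5. Acylation with methyl chlorooxalate (DMAP, Et3N, CH2Cl2) would give mixed methyl oxalate F6, and Bu3SnH with AIBN in refluxing toluene (Barton-type radical deoxygenation of a tertiary oxalate) would replace C–O by C–H with B2 untouched, giving 16.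

3. Step 8.
   - What may go wrong: the tertiary carbanion may not reach an ester carbonyl flanked by two fully substituted carbons, so that O-acylation to an enol lactone or cleavage of the diketone takes over.
   - Fallback (aldol closure on an aldehyde in place of Claisen closure on the ester, sets out from 14, returns at 15): the diketone would be masked as its sodium enolate (NaH, THF) and the ester alone reduced with LiAlH4 at 0 °C to hydroxymethyl diketone F7. Oxidation with Pr4N[RuO4] (cat.) and NMO would give keto aldehyde F8. KOtBu (2.2 equiv) in THF at −40 → 0 °C should bring about intramolecular aldol addition of the isopropyl carbon to the much more electrophilic aldehyde, giving ring-A hydroxy dione F9. A second Pr4N[RuO4]/NMO oxidation of the secondary alcohol would give 15.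

**Further compounds**
F1 | step 4 | 4-methylpent-3-enylmagnesium bromide | CC(C)=CCC[Mg]Br
F2 | step 4 | dimethyl 2-[(1S,5R)-6,6-dimethyl-2-(4-methylpent-3-enyl)bicyclo[3.1.1]heptan-2-yl]malonate (side chain anti to the gem-dimethyl bridge) | COC(=O)C(C(=O)OC)[C@@]1(CCC=C(C)C)CC[C@@H]2C[C@H]1C2(C)C
F3 | step 5 | hydroxy diketone ester (as 14, with 2-hydroxypropan-2-yl on B2) | CC(C)C(=O)C(C)C(=O)[C@@]2(C(=O)OC)[C@@H](C(C)(C)O)CC[C@@]21CC[C@@H]2C[C@H]1C2(C)C
F4 | step 5 | hydroxy trione (as 15, with 2-hydroxypropan-2-yl on B2) | OC1=C(C)C(=O)[C@@]2(C(=O)C1(C)C)[C@@H](C(C)(C)O)CC[C@@]21CC[C@@H]2C[C@H]1C2(C)C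
F5 | step 5 | hydroxy methyl enol ether (as 16, with 2-hydroxypropan-2-yl on B2) | COC1=C(C)C(=O)[C@@]2(C(=O)C1(C)C)[C@@H](C(C)(C)O)CC[C@@]21CC[C@@H]2C[C@H]1C2(C)C
F6 | step 5 | mixed methyl oxalate of F5 | COC1=C(C)C(=O)[C@@]2(C(=O)C1(C)C)[C@@H](C(C)(C)OC(=O)C(=O)OC)CC[C@@]21CC[C@@H]2C[C@H]1C2(C)C
F7 | step 8 | hydroxymethyl diketone (as 14, with CH2OH in place of CO2Me) | CC(C)C(=O)C(C)C(=O)[C@@]2(CO)[C@@H](C(C)C)CC[C@@]21CC[C@@H]2C[C@H]1C2(C)C
F8 | step 8 | keto aldehyde (as 14, with CHO in place of CO2Me) | CC(C)C(=O)C(C)C(=O)[C@@]2(C=O)[C@@H](C(C)C)CC[C@@]21CC[C@@H]2C[C@H]1C2(C)C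
F9 | step 8 | ring-A hydroxy dione (as 15, with CH–OH in place of the lone ketone between B1 and CMe2, both epimers) | OC1=C(C)C(=O)[C@@]2(C(O)C1(C)C)[C@@H](C(C)C)CC[C@@]21CC[C@@H]2C[C@H]1C2(C)C
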